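The plan rests on cutting the bond between the cresol ring and the tertiary carbinol carbon, and on treating the isobutyryloxymethyl arm as a masked carboxyl group. The key step exploits the free phenolic O-H on the ring carbon next to the arylated one. As a titanium phenolate it guides the ketone of an 8-phenylmenthyl 3-acyloxypyruvate to the ortho C-H of m-cresol. It then closes a temporary five-membered lactone that expels the auxiliary. One telescoped operation thus forms the aryl-carbon bond, sets the tetrasubstituted stereocentre and distinguishes the two arms by oxidation level. Directed lactone reduction and isobutyrylation complete the target.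

Key step: step 3

Assumption: the target SMILES is read as (S) at the carbinol carbon and (R) in the 2-methylbutanoyl group, and (R)-2-methylbutanoic acid is taken as a purchasable enantiopure acid.

Step 1
Reactants: 1 3-bromopyruvic acid; 2 (−)-8-phenylmenthol
Product: 3 (1R,2S,5R)-8-phenylmenthyl 3-bromo-2-oxopropanoate
Conditions: TsOH·H2O (5 mol %), benzene, reflux, azeotropic removal of water
Reagents that add atoms: none
Why: Acid-catalysed Fischer esterification with azeotropic water removal is the usual entry to 8-phenylmenthyl α-keto esters and leaves the three stereocentres of the auxiliary untouched.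

Step 2
Reactants: 3 (1R,2S,5R)-8-phenylmenthyl 3-bromo-2-oxopropanoate; 4 (R)-2-methylbutanoic acid
Product: 6 (1R,2S,5R)-8-phenylmenthyl 3-{[(2R)-2-methylbutanoyl]oxy}-2-oxopropanoate, via cesium carboxylate 5 (not isolated)
Conditions: 4, Cs2CO3 (0.55 equiv), DMF, 0 °C; then 3, 0 °C to rt
Reagents that add atoms: none
Why: This is an SN2 displacement of the carbonyl-activated primary bromide by a weakly basic carboxylate, as in phenacyl ester formation, and it does not touch the α-stereocentre of the acid.

Step 3
Reactants: 6 (1R,2S,5R)-8-phenylmenthyl 3-{[(2R)-2-methylbutanoyl]oxy}-2-oxopropanoate; 7 m-cresol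
Product: 10 [(3R)-3-hydroxy-6-methyl-2-oxo-2,3-dihydro-1-benzofuran-3-yl]methyl (2R)-2-methylbutanoate, via aryloxytitanium trichloride 8 (not isolated), via open hydroxy ester 9 (not isolated)
Conditions: 7, TiCl4 (1.1 equiv), CH2Cl2, −30 °C; then 6, −30 to 0 °C; aq. NH4Cl; crude 9, TsOH·H2O (5 mol %), toluene, 60 °C
Reagents that add atoms: none
Why: m-Cresol and TiCl4 give 8, whose tetravalent titanium centre chelates the two adjacent carbonyl oxygens of 6 and delivers ring carbon C6 (ortho to oxygen, para to methyl) to the ketone carbon through a closed six-membered transition state, after which proton loss restores the arene and gives 9. This is the known ortho-specific Friedel-Crafts hydroxyalkylation of titanium phenolates by chiral pyruvate and glyoxylate esters, followed by the known acid-catalysed lactonisation to a 3-hydroxybenzofuran-2-one. The only ring closed, the five-membered lactone of 10, forms by 5-exo-trig attack of the phenol oxygen on the auxiliary ester carbonyl and loss of 8-phenylmenthol, helped by the gem-disubstituent effect of the fully substituted C3. The new stereocentre is controlled by the auxiliary: its cumyl phenyl group stacks over the s-cis chelated dicarbonyl and covers the Re face, so the arene adds to the Si face of the ketone (O > CO2R > CH2O), which means (R) in 9 and 10 and (S) in the target. Regioselectivity among C2, C4 and C6 of m-cresol is secured by the Ti-O tether, which excludes the para position C4, and by the C3 methyl group, which crowds C2 and activates C6. Chemoselectivity for the ketone over the two ester carbonyls follows from its higher electrophilicity inside the chelate.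

Step 4
Reactants: 10 [(3R)-3-hydroxy-6-methyl-2-oxo-2,3-dihydro-1-benzofuran-3-yl]methyl (2R)-2-methylbutanoate
Product: 11 (2S)-2,3-dihydroxy-2-(2-hydroxy-4-methylphenyl)propyl (2R)-2-methylbutanoate
Conditions: BH3·SMe2 (2 equiv), NaBH4 (5 mol %), THF, 0 °C to rt; MeOH quench, co-evaporation; used at once
Reagents that add atoms: none
Why: In this hydroxyl-directed borane reduction of an α-hydroxy ester the tertiary hydroxyl binds boron and passes hydride to the adjacent aryl lactone carbonyl much faster than borane attacks the branched aliphatic ester, and the non-basic medium holds back acyl migration, so the carbinol configuration should be kept.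

Step 5
Reactants: 11 (2S)-2,3-dihydroxy-2-(2-hydroxy-4-methylphenyl)propyl (2R)-2-methylbutanoate
Product: 13 (2S)-2-hydroxy-2-(2-hydroxy-4-methylphenyl)-3-(2-methylpropanoyloxy)propyl (2R)-2-methylbutanoate (target), via aryl isobutyrate 12 (not isolated)
Conditions: isobutyric anhydride (2.5 equiv), Et3N (3 equiv), DMAP (5 mol %), THF, 0 °C; then pyrrolidine (4 equiv), 0 °C to rt
Reagents that add atoms: isobutyric anhydride, CC(C)C(=O)OC(=O)C(C)C
Why: DMAP-catalysed acylation should esterify the primary alcohol and the phenol but not the hindered tertiary alcohol, and chemoselective aminolysis then cleaves the aryl ester, the only activated ester present, so any degree of phenol acylation converges on 13 without touching a stereocentre.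

Compound list
1 | 3-bromopyruvic acid (3-bromo-2-oxopropanoic acid) | OC(=O)C(=O)CBr | starting material
2 | (−)-8-phenylmenthol, (1R,2S,5R)-5-methyl-2-(2-phenylpropan-2-yl)cyclohexan-1-ol | O[C@@H]1C[C@H](C)CC[C@H]1C(C)(C)c1ccccc1 | starting material
3 | (1R,2S,5R)-8-phenylmenthyl 3-bromo-2-oxopropanoate | BrCC(=O)C(=O)O[C@@H]1C[C@H](C)CC[C@H]1C(C)(C)c1ccccc1 | intermediate
4 | (R)-2-methylbutanoic acid | CC[C@@H](C)C(=O)O | starting material
5 | cesium (R)-2-methylbutanoate | CC[C@@H](C)C(=O)[O-].[Cs+] | intermediate
6 | (1R,2S,5R)-8-phenylmenthyl 3-{[(2R)-2-methylbutanoyl]oxy}-2-oxopropanoate | CC[C@@H](C)C(=O)OCC(=O)C(=O)O[C@@H]1C[C@H](C)CC[C@H]1C(C)(C)c1ccccc1 | intermediate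
7 | m-cresol (3-methylphenol) | Cc1cccc(O)c1 | starting material
8 | (3-methylphenoxy)titanium trichloride | Cc1cccc(O[Ti](Cl)(Cl)Cl)c1 | intermediate
9 | (1R,2S,5R)-8-phenylmenthyl (2R)-2-hydroxy-2-(2-hydroxy-4-methylphenyl)-3-{[(2R)-2-methylbutanoyl]oxy}propanoate | CC[C@@H](C)C(=O)OC[C@@](O)(C(=O)O[C@@H]1C[C@H](C)CC[C@H]1C(C)(C)c1ccccc1)c1ccc(C)cc1O | intermediate
10 | [(3R)-3-hydroxy-6-methyl-2-oxo-2,3-dihydro-1-benzofuran-3-yl]methyl (2R)-2-methylbutanoate | CC[C@@H](C)C(=O)OC[C@@]1(O)C(=O)Oc2cc(C)ccc21 | intermediate
11 | (2S)-2,3-dihydroxy-2-(2-hydroxy-4-methylphenyl)propyl (2R)-2-methylbutanoate | CC[C@@H](C)C(=O)OC[C@@](O)(CO)c1ccc(C)cc1O | intermediate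
12 | (2S)-2-hydroxy-2-[4-methyl-2-(2-methylpropanoyloxy)phenyl]-3-(2-methylpropanoyloxy)propyl (2R)-2-methylbutanoate | CC[C@@H](C)C(=O)OC[C@@](O)(COC(=O)C(C)C)c1ccc(C)cc1OC(=O)C(C)C | intermediate
13 | (2S)-2-hydroxy-2-(2-hydroxy-4-methylphenyl)-3-(2-methylpropanoyloxy)propyl (2R)-2-methylbutanoate | CC[C@@H](C)C(=O)OC[C@@](O)(COC(=O)C(C)C)c1ccc(C)cc1O | target

Total step count: 5
Longest linear sequence: 5 (steps 1 to 5)

Steps most likely to fail

**Step 3.**
- What may go wrong: the ketoester may enolise or bind titanium through the wrong oxygens, so that C-C bond formation stalls. Facial shielding may be eroded, or the hindered auxiliary may leave too slowly in the lactonisation.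
- Fallback: the arene becomes a preformed organometallic instead of a phenolate.
- Setting out from 7, protection with MOMCl and diisopropylethylamine should give 1-(methoxymethoxy)-3-methylbenzene F1.
- Directed ortho-lithiation (t-BuLi, Et2O, 0 °C) at the less hindered position para to methyl should give [2-(methoxymethoxy)-4-methylphenyl]lithium F2.
- This is added at −78 °C to 6 precomplexed with MgBr2·OEt2. The reaction is a chelation-controlled 1,2-addition to an 8-phenylmenthyl α-keto ester with the same Si-face preference, and it should give the MOM-protected hydroxy ester F3.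
- Aqueous HCl in THF removes the MOM group, and the sequence comes back to the route at 9, which is lactonised as in step 3.

**Step 4.**
- What may go wrong: hydride may also attack the aliphatic ester. The 2-methylbutanoyl group may also migrate to the newly freed primary oxygen, which would scramble the carbinol configuration.
- Fallback: the carboxyl carbon is lowered one oxidation level at a time with reagents that ignore esters.
- Setting out from 10, ring opening with morpholine (THF, rt) should give the morpholine amide F4.
- Cp2Zr(H)Cl (3.5 equiv, THF, rt) should reduce the amide to the aldehyde level in the presence of the ester, and the aldehyde closes on the phenol to the lactol F5.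
- Hydroxyl-directed reduction with NaBH(OAc)3 in AcOH-MeCN at −20 °C, a weakly acidic medium without free alkoxide, comes back to the route at 11.

**Step 1.**
- What may go wrong: bromopyruvic acid may break down thermally, lose HBr or form a ketal before the hindered secondary alcohol is acylated.
- Fallback: the bromine is introduced after the ester bond.
- Setting out from 2, esterification with pyruvic acid (TsOH·H2O, benzene, reflux, azeotropic removal of water) should give 8-phenylmenthyl pyruvate F6.
- Acid-catalysed monobromination of its only enolisable position (Br2, CH2Cl2, 40 °C) comes back to the route at 3.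

Further compounds
F1 | step 3 | 1-(methoxymethoxy)-3-methylbenzene | COCOc1cccc(C)c1
F2 | step 3 | [2-(methoxymethoxy)-4-methylphenyl]lithium | COCOc1cc(C)ccc1[Li]
F3 | step 3 | (1R,2S,5R)-8-phenylmenthyl (2R)-2-hydroxy-2-[2-(methoxymethoxy)-4-methylphenyl]-3-{[(2R)-2-methylbutanoyl]oxy}propanoate | CC[C@@H](C)C(=O)OC[C@@](O)(C(=O)O[C@@H]1C[C@H](C)CC[C@H]1C(C)(C)c1ccccc1)c1ccc(C)cc1OCOC
F4 | step 4 | (2R)-2-hydroxy-2-(2-hydroxy-4-methylphenyl)-3-(morpholin-4-yl)-3-oxopropyl (2R)-2-methylbutanoate | CC[C@@H](C)C(=O)OC[C@@](O)(C(=O)N1CCOCC1)c1ccc(C)cc1O
F5 | step 4 | [(3R)-2,3-dihydroxy-6-methyl-2,3-dihydro-1-benzofuran-3-yl]methyl (2R)-2-methylbutanoate (anomeric mixture at C2) | CC[C@@H](C)C(=O)OC[C@@]1(O)C(O)Oc2cc(C)ccc21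
F6 | step 1 | (1R,2S,5R)-8-phenylmenthyl 2-oxopropanoate | CC(=O)C(=O)O[C@@H]1C[C@H](C)CC[C@H]1C(C)(C)c1ccccc1
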